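**Plan**

- Cuts (side chain numbered C1–C40 from the ring CH2): the quinone is taken back to a 1,2,3,4‑tetramethoxy‑5‑methylbenzene ring (oxidative demethylation last). The chain is cut at C7–C8, between the methyl‑bearing sp2 carbon of the C6=C7 olefin and its CH2 neighbour, giving an aryl C9 alkenyl iodide and a C33 alkyl boronate.
- Aryl half: ArCH2–C2 (syn‑methylalumination of a pentynyl ether, then alkenylalane/benzyl chloride coupling) and C6=C7 (Stork–Zhao Wittig). Boronate half: C8–C9 (boryl‑methylation with CH2(Bpin)2), C20–C21 (allylic sulfone alkylation), C32–C33 (copper‑catalysed Grignard/allylic bromide coupling).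
- Forward order: (R)‑citronellyl Grignard + ω‑bromofarnesyl silyl ether → C25; its sulfone + the same ω‑bromofarnesyl block → C40; + CH2Bpin → C41 boronate. Separately arene + C6 unit → aldehyde → (6Z)‑iodide. Union at C7–C8, quinone unmasked last.
- Enabling feature: C7 carries only a methyl and the primary C8 methylene in an isolated trisubstituted olefin. This is what a 1,2‑shift of a primary alkyl from four‑coordinate boron to the α‑carbon of an α‑methylalkenyl boronate, followed by anti B/I elimination, delivers. The benzene ring is hexasubstituted (no aryl C–H) and all other C=C bonds are unactivated, so iodine should discriminate.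
- Stereochemistry: six E‑olefins come from two (2E,6E)‑farnesol‑derived blocks (block terminus by E‑selective allylic oxidation). C2=C3 comes from syn‑carboalumination and retentive coupling, C6=C7 from the stereoinvertive union of the (6Z)‑iodide. C35 (S) is C3 of (R)‑citronellyl bromide and is never touched.

Key step: step 17

Remark: tert‑butyl(dimethyl)(pent‑4‑yn‑1‑yloxy)silane is taken as a catalogue compound (otherwise one silylation from pent‑4‑yn‑1‑ol); the C35 centre of the target (S) has the same spatial arrangement as C3 of (R)‑citronellyl bromide, the letter changing only because the CIP ranking of the two chain arms changes.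

**Route**

Step 1
Reactants: 1 (2E,6E)-farnesol [(2E,6E)-3,7,11-trimethyldodeca-2,6,10-trien-1-ol]
Product: 2 tert-butyl(diphenyl){[(2E,6E)-3,7,11-trimethyldodeca-2,6,10-trien-1-yl]oxy}silane
Conditions: TBDPSCl, imidazole, DMF, 0 °C → rt
Reagents that add atoms: tert-butyl(chloro)diphenylsilane CC(C)(C)[Si](Cl)(c1ccccc1)c1ccccc1
Why: Imidazole‑promoted silylation of the primary allylic alcohol installs a silyl ether that should survive the Riley oxidation, Grignard, organolithium and hydride conditions that follow.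

Step 2
Reactants: 2 tert-butyl(diphenyl){[(2E,6E)-3,7,11-trimethyldodeca-2,6,10-trien-1-yl]oxy}silane
Product: 3 (2E,6E,10E)-12-{[tert-butyl(diphenyl)silyl]oxy}-2,6,10-trimethyldodeca-2,6,10-trien-1-ol
Conditions: SeO2 (0.1 equiv), t-BuOOH (2 equiv), salicylic acid (0.1 equiv), CH2Cl2, 0 °C → rt, stopped at partial conversion, 2 recycled
Reagents that add atoms: tert-butyl hydroperoxide CC(C)(C)OO (terminal oxidant, source of the new oxygen by way of selenium dioxide O=[Se]=O)
Why: Catalytic Riley allylic oxidation (ene reaction then [2,3]-sigmatropic shift) should hydroxylate the (E)-methyl of the terminal isopropylidene group preferentially, giving the (E)-allylic alcohol.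

Step 3
Reactants: 3 (2E,6E,10E)-12-{[tert-butyl(diphenyl)silyl]oxy}-2,6,10-trimethyldodeca-2,6,10-trien-1-ol
Product: 4 {[(2E,6E,10E)-12-bromo-3,7,11-trimethyldodeca-2,6,10-trien-1-yl]oxy}(tert-butyl)diphenylsilane
Conditions: CBr4, PPh3, CH2Cl2, 0 °C
Reagents that add atoms: carbon tetrabromide BrC(Br)(Br)Br
Why: Appel bromination should convert the primary allylic alcohol to the bromide by SN2 displacement of the oxyphosphonium group under neutral conditions, without allylic transposition.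

Step 4
Reactants: 5 (R)-citronellyl bromide [(6R)-8-bromo-2,6-dimethyloct-2-ene]; 4 {[(2E,6E,10E)-12-bromo-3,7,11-trimethyldodeca-2,6,10-trien-1-yl]oxy}(tert-butyl)diphenylsilane
Product: 7 tert-butyl(diphenyl){[(2E,6E,10E,15S)-3,7,11,15,19-pentamethylicosa-2,6,10,18-tetraen-1-yl]oxy}silane, via [(3R)-3,7-dimethyloct-6-en-1-yl]magnesium bromide 6 (not isolated)
Conditions: Mg, THF, rt → 40 °C; then 4, Li2CuCl4 (3 mol %), THF, −78 → 0 °C
Reagents that add atoms: none
Why: The Li2CuCl4‑catalysed coupling of a primary alkyl Grignard reagent with a primary allylic bromide should proceed by direct SN2 substitution with retention of the (10E)-olefin, and the stereocentre is carried over unchanged from 5.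

Step 5
Reactants: 7 tert-butyl(diphenyl){[(2E,6E,10E,15S)-3,7,11,15,19-pentamethylicosa-2,6,10,18-tetraen-1-yl]oxy}silane
Product: 8 (2E,6E,10E,15S)-3,7,11,15,19-pentamethylicosa-2,6,10,18-tetraen-1-ol
Conditions: TBAF, THF, 0 °C → rt
Reagents that add atoms: none
Why: Fluoride‑mediated desilylation frees the primary allylic alcohol without touching the isolated olefins.

Step 6
Reactants: 8 (2E,6E,10E,15S)-3,7,11,15,19-pentamethylicosa-2,6,10,18-tetraen-1-ol
Product: 10 {[(2E,6E,10E,15S)-3,7,11,15,19-pentamethylicosa-2,6,10,18-tetraen-1-yl]sulfonyl}benzene, via (2E,6E,10E,15S)-1-bromo-3,7,11,15,19-pentamethylicosa-2,6,10,18-tetraene 9 (not isolated)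
Conditions: PBr3 (0.4 equiv), Et2O, 0 °C; crude 9, PhSO2Na, DMF, rt
Reagents that add atoms: phosphorus tribromide BrP(Br)Br (bromine of 9); sodium benzenesulfinate [Na+].[O-]S(=O)c1ccccc1
Why: Bromination of the primary allylic alcohol followed by SN2 S‑alkylation of the sulfinate should give the primary allylic sulfone with the (2E)-olefin intact.

Step 7
Reactants: 10 {[(2E,6E,10E,15S)-3,7,11,15,19-pentamethylicosa-2,6,10,18-tetraen-1-yl]sulfonyl}benzene; 4 {[(2E,6E,10E)-12-bromo-3,7,11-trimethyldodeca-2,6,10-trien-1-yl]oxy}(tert-butyl)diphenylsilane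
Product: 12 tert-butyl{[(2E,6E,10E,14E,18E,22E,27S)-3,7,11,15,19,23,27,31-octamethyl-13-(phenylsulfonyl)dotriaconta-2,6,10,14,18,22,30-heptaen-1-yl]oxy}diphenylsilane, via α-lithiated sulfone 11 (not isolated)
Conditions: n-BuLi, THF/DMPU, −78 °C; then 4, −78 → −20 °C
Reagents that add atoms: none
Why: Alkylation of the α‑sulfonyl allylic carbanion at its α‑carbon with the primary allylic bromide (allylic sulfone alkylation) joins the two farnesyl‑type blocks head to tail; the sulfone‑bearing C13 forms as a mixture of epimers, which is immaterial because the centre is removed in step 8.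

Step 8
Reactants: 12 tert-butyl{[(2E,6E,10E,14E,18E,22E,27S)-3,7,11,15,19,23,27,31-octamethyl-13-(phenylsulfonyl)dotriaconta-2,6,10,14,18,22,30-heptaen-1-yl]oxy}diphenylsilane
Product: 13 tert-butyl{[(2E,6E,10E,14E,18E,22E,27S)-3,7,11,15,19,23,27,31-octamethyldotriaconta-2,6,10,14,18,22,30-heptaen-1-yl]oxy}diphenylsilane
Conditions: PdCl2(dppp) (5 mol %), LiBHEt3 (2.5 equiv), THF, 0 °C → rt
Reagents that add atoms: none
Why: Palladium‑catalysed reductive desulfonylation (ionisation to a π‑allylpalladium species and hydride delivery to the less substituted terminus) should remove the sulfonyl group while keeping the C14=C15 bond in place and E.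

Step 9
Reactants: 13 tert-butyl{[(2E,6E,10E,14E,18E,22E,27S)-3,7,11,15,19,23,27,31-octamethyldotriaconta-2,6,10,14,18,22,30-heptaen-1-yl]oxy}diphenylsilane
Product: 14 (2E,6E,10E,14E,18E,22E,27S)-3,7,11,15,19,23,27,31-octamethyldotriaconta-2,6,10,14,18,22,30-heptaen-1-ol
Conditions: TBAF, THF, 0 °C → rt
Reagents that add atoms: none
Why: Fluoride‑mediated desilylation frees the primary allylic alcohol.

Step 10
Reactants: 14 (2E,6E,10E,14E,18E,22E,27S)-3,7,11,15,19,23,27,31-octamethyldotriaconta-2,6,10,14,18,22,30-heptaen-1-ol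
Product: 15 (2E,6E,10E,14E,18E,22E,27S)-1-bromo-3,7,11,15,19,23,27,31-octamethyldotriaconta-2,6,10,14,18,22,30-heptaene
Conditions: PBr3 (0.4 equiv), pyridine (cat.), Et2O, 0 °C
Reagents that add atoms: phosphorus tribromide BrP(Br)Br
Why: Bromination of a primary polyprenyl alcohol with PBr3 at low temperature is the standard way to the primary allylic bromide without transposition.

Step 11
Reactants: 15 (2E,6E,10E,14E,18E,22E,27S)-1-bromo-3,7,11,15,19,23,27,31-octamethyldotriaconta-2,6,10,14,18,22,30-heptaene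
Product: 16 4,4,5,5-tetramethyl-2-[(3E,7E,11E,15E,19E,23E,28S)-4,8,12,16,20,24,28,32-octamethyltritriaconta-3,7,11,15,19,23,31-heptaen-1-yl]-1,3,2-dioxaborolane
Conditions: CH2(Bpin)2 (1.5 equiv), NaOt-Bu (1.5 equiv), THF, rt; then 15, rt
Reagents that add atoms: bis(pinacolboryl)methane CC1(C)OB(CB2OC(C)(C)C(C)(C)O2)OC1(C)C
Why: Alkoxide‑promoted deborylative alkylation of the geminal bis(boronate) (tert‑butoxide adds to one boron and the resulting α‑boryl carbanion equivalent displaces the primary allylic bromide by SN2) should give the homoallylic boronic ester and brings in the carbon that becomes C8.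

Step 12
Reactants: 17 2,3,4,5-tetramethoxytoluene (1,2,3,4-tetramethoxy-5-methylbenzene)
Product: 18 1-(chloromethyl)-2,3,4,5-tetramethoxy-6-methylbenzene
Conditions: (CH2O)n, conc. aq. HCl, HCl (g), 1,4-dioxane, rt → 40 °C
Reagents that add atoms: formaldehyde (as paraformaldehyde) C=O; hydrogen chloride Cl
Why: Blanc chloromethylation of the electron‑rich arene can only occur at its single free ring position.

Step 13
Reactants: 19 tert-butyl(dimethyl)(pent-4-yn-1-yloxy)silane; 18 1-(chloromethyl)-2,3,4,5-tetramethoxy-6-methylbenzene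
Product: 21 tert-butyl(dimethyl){[(4E)-4-methyl-6-(2,3,4,5-tetramethoxy-6-methylphenyl)hex-4-en-1-yl]oxy}silane, via (E)-alkenyl(dimethyl)alane 20 (not isolated)
Conditions: Me3Al (2 equiv), Cp2ZrCl2 (0.25 equiv), ClCH2CH2Cl, rt; then 18, NiCl2(PPh3)2 (3 mol %)/n-BuLi (6 mol %), THF, rt
Reagents that add atoms: trimethylaluminium C[Al](C)C
Why: Zirconium‑catalysed syn‑methylalumination of the terminal alkyne places methyl and aluminium cis, and the cross‑coupling of the alkenylalane with the benzylic chloride under zerovalent nickel catalysis proceeds with retention, so the C2=C3 olefin should form E.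

Step 14
Reactants: 21 tert-butyl(dimethyl){[(4E)-4-methyl-6-(2,3,4,5-tetramethoxy-6-methylphenyl)hex-4-en-1-yl]oxy}silane
Product: 22 (4E)-4-methyl-6-(2,3,4,5-tetramethoxy-6-methylphenyl)hex-4-en-1-ol
Conditions: TBAF, THF, rt
Reagents that add atoms: none
Why: Fluoride‑mediated desilylation frees the primary alcohol.

Step 15
Reactants: 22 (4E)-4-methyl-6-(2,3,4,5-tetramethoxy-6-methylphenyl)hex-4-en-1-ol
Product: 23 (4E)-4-methyl-6-(2,3,4,5-tetramethoxy-6-methylphenyl)hex-4-enal
Conditions: Dess–Martin periodinane, CH2Cl2, rt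
Reagents that add atoms: none
Why: Dess–Martin oxidation converts the primary alcohol to the aldehyde under mild conditions that leave the electron‑rich arene and the olefin alone.

Step 16
Reactants: 23 (4E)-4-methyl-6-(2,3,4,5-tetramethoxy-6-methylphenyl)hex-4-enal
Product: 24 1-[(2E,6Z)-7-iodo-3-methylocta-2,6-dien-1-yl]-2,3,4,5-tetramethoxy-6-methylbenzene
Conditions: [Ph3PEt]I, n-BuLi, THF, rt; I2, −78 °C; NaN(SiMe3)2, −20 °C; then 23, −78 °C → rt
Reagents that add atoms: ethyltriphenylphosphonium iodide CC[P+](c1ccccc1)(c1ccccc1)c1ccccc1.[I-]; iodine II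
Why: The Stork–Zhao Wittig reaction of the non‑stabilised α‑iodo ylide should pass through the kinetically favoured cis‑oxaphosphetane and give the (Z)-α‑iodoalkene, with iodine cis to the C5 chain.

Step 17
Reactants: 24 1-[(2E,6Z)-7-iodo-3-methylocta-2,6-dien-1-yl]-2,3,4,5-tetramethoxy-6-methylbenzene; 16 4,4,5,5-tetramethyl-2-[(3E,7E,11E,15E,19E,23E,28S)-4,8,12,16,20,24,28,32-octamethyltritriaconta-3,7,11,15,19,23,31-heptaen-1-yl]-1,3,2-dioxaborolane
Product: 28 1-[(2E,6E,10E,14E,18E,22E,26E,30E,35S)-3,7,11,15,19,23,27,31,35,39-decamethyltetraconta-2,6,10,14,18,22,26,30,38-nonaen-1-yl]-2,3,4,5-tetramethoxy-6-methylbenzene, via alkenyllithium 25 (not isolated), via lithium boronate complex 26 (not isolated), via β-iodoalkyl boronic ester 27 (not isolated)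
Conditions: 24 (1.1 equiv), t-BuLi (2.0 equiv per iodide), Et2O/THF, −78 °C; 16, −78 °C; I2 (1.2 equiv), THF/MeOH, −78 °C; NaOMe, MeOH, −78 °C → rt
Reagents that add atoms: none
Why: Iodine–lithium exchange on 24 gives the configurationally stable alkenyllithium 25 (lithium cis to C5), which adds to boron of 16 to form the four‑coordinate boronate 26; iodine then attacks the electron‑rich C6=C7 bond of 26 and the primary alkyl group (C8) migrates from boron to C7 anti to the incoming iodine, which creates the C7–C8 bond and gives the β‑iodoalkyl boronic ester 27. Methoxide then adds to boron and triggers anti‑periplanar elimination of boron and iodide, so that C8 ends up trans to C5: iodine is replaced by C8 with inversion of olefin geometry, which is why the (6Z)-iodide is the correct precursor of the (6E)-olefin. The closest known reaction type is the Zweifel olefination of alkenyllithium reagents with primary alkyl pinacol boronic esters to give trisubstituted alkenes. No ring is closed and no lasting stereocentre is made: the two centres of 27 are transient, both anti adducts collapse to the same olefin, and C35 is remote and untouched. The selectivity needed is reaction of iodine at the boronate‑activated C6=C7 bond in the presence of eight isolated trisubstituted alkenes; this should be secured by the far higher nucleophilicity of the alkenyl boronate at −78 °C, by near‑stoichiometric iodine and by the hexasubstituted arene offering no position for iodination, while migration of the carbon group instead of a pinacol oxygen is the normal course for boronic esters.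

Step 18
Reactants: 28 1-[(2E,6E,10E,14E,18E,22E,26E,30E,35S)-3,7,11,15,19,23,27,31,35,39-decamethyltetraconta-2,6,10,14,18,22,26,30,38-nonaen-1-yl]-2,3,4,5-tetramethoxy-6-methylbenzene
Product: 29 2-[(2E,6E,10E,14E,18E,22E,26E,30E,35S)-3,7,11,15,19,23,27,31,35,39-decamethyltetraconta-2,6,10,14,18,22,26,30,38-nonaen-1-yl]-5,6-dimethoxy-3-methylcyclohexa-2,5-diene-1,4-dione (CNP0144872.1)
Conditions: (NH4)2Ce(NO3)6 (2.5 equiv), MeCN/CH2Cl2/H2O, 0 °C
Reagents that add atoms: water O
Why: Oxidative demethylation by tetravalent cerium should convert the para‑related methoxy groups flanking the alkyl and methyl substituents into the 1,4‑quinone (water attacks the arene radical cation and methanol is lost), the isolated olefins being much harder to oxidise than the tetramethoxyarene.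

**Compound list**

1 | (2E,6E)-farnesol | OC/C=C(\C)CC/C=C(\C)CCC=C(C)C | starting material
2 | tert-butyl(diphenyl){[(2E,6E)-3,7,11-trimethyldodeca-2,6,10-trien-1-yl]oxy}silane | CC(C)(C)[Si](c1ccccc1)(c1ccccc1)OC/C=C(\C)CC/C=C(\C)CCC=C(C)C | intermediate
3 | (2E,6E,10E)-12-{[tert-butyl(diphenyl)silyl]oxy}-2,6,10-trimethyldodeca-2,6,10-trien-1-ol | CC(C)(C)[Si](c1ccccc1)(c1ccccc1)OC/C=C(\C)CC/C=C(\C)CC/C=C(\C)CO | intermediate
4 | {[(2E,6E,10E)-12-bromo-3,7,11-trimethyldodeca-2,6,10-trien-1-yl]oxy}(tert-butyl)diphenylsilane | CC(C)(C)[Si](c1ccccc1)(c1ccccc1)OC/C=C(\C)CC/C=C(\C)CC/C=C(\C)CBr | intermediate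
5 | (R)-citronellyl bromide, (6R)-8-bromo-2,6-dimethyloct-2-ene | BrCC[C@H](C)CCC=C(C)C | starting material
6 | [(3R)-3,7-dimethyloct-6-en-1-yl]magnesium bromide | Br[Mg]CC[C@H](C)CCC=C(C)C | intermediate (not isolated)
7 | tert-butyl(diphenyl){[(2E,6E,10E,15S)-3,7,11,15,19-pentamethylicosa-2,6,10,18-tetraen-1-yl]oxy}silane | CC(C)(C)[Si](c1ccccc1)(c1ccccc1)OC/C=C(\C)CC/C=C(\C)CC/C=C(\C)CCC[C@H](C)CCC=C(C)C | intermediate
8 | (2E,6E,10E,15S)-3,7,11,15,19-pentamethylicosa-2,6,10,18-tetraen-1-ol | OC/C=C(\C)CC/C=C(\C)CC/C=C(\C)CCC[C@H](C)CCC=C(C)C | intermediate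
9 | (2E,6E,10E,15S)-1-bromo-3,7,11,15,19-pentamethylicosa-2,6,10,18-tetraene | BrC/C=C(\C)CC/C=C(\C)CC/C=C(\C)CCC[C@H](C)CCC=C(C)C | intermediate (not isolated)
10 | {[(2E,6E,10E,15S)-3,7,11,15,19-pentamethylicosa-2,6,10,18-tetraen-1-yl]sulfonyl}benzene | O=S(=O)(C/C=C(\C)CC/C=C(\C)CC/C=C(\C)CCC[C@H](C)CCC=C(C)C)c1ccccc1 | intermediate
11 | [(2E,6E,10E,15S)-3,7,11,15,19-pentamethyl-1-(phenylsulfonyl)icosa-2,6,10,18-tetraen-1-yl]lithium | [Li]C(/C=C(\C)CC/C=C(\C)CC/C=C(\C)CCC[C@H](C)CCC=C(C)C)S(=O)(=O)c1ccccc1 | intermediate (not isolated)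
12 | tert-butyl{[(2E,6E,10E,14E,18E,22E,27S)-3,7,11,15,19,23,27,31-octamethyl-13-(phenylsulfonyl)dotriaconta-2,6,10,14,18,22,30-heptaen-1-yl]oxy}diphenylsilane (both C13 epimers) | CC(C)(C)[Si](c1ccccc1)(c1ccccc1)OC/C=C(\C)CC/C=C(\C)CC/C=C(\C)CC(/C=C(\C)CC/C=C(\C)CC/C=C(\C)CCC[C@H](C)CCC=C(C)C)S(=O)(=O)c1ccccc1 | intermediate
13 | tert-butyl{[(2E,6E,10E,14E,18E,22E,27S)-3,7,11,15,19,23,27,31-octamethyldotriaconta-2,6,10,14,18,22,30-heptaen-1-yl]oxy}diphenylsilane | CC(C)(C)[Si](c1ccccc1)(c1ccccc1)OC/C=C(\C)CC/C=C(\C)CC/C=C(\C)CC/C=C(\C)CC/C=C(\C)CC/C=C(\C)CCC[C@H](C)CCC=C(C)C | intermediate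
14 | (2E,6E,10E,14E,18E,22E,27S)-3,7,11,15,19,23,27,31-octamethyldotriaconta-2,6,10,14,18,22,30-heptaen-1-ol | OC/C=C(\C)CC/C=C(\C)CC/C=C(\C)CC/C=C(\C)CC/C=C(\C)CC/C=C(\C)CCC[C@H](C)CCC=C(C)C | intermediate
15 | (2E,6E,10E,14E,18E,22E,27S)-1-bromo-3,7,11,15,19,23,27,31-octamethyldotriaconta-2,6,10,14,18,22,30-heptaene | BrC/C=C(\C)CC/C=C(\C)CC/C=C(\C)CC/C=C(\C)CC/C=C(\C)CC/C=C(\C)CCC[C@H](C)CCC=C(C)C | intermediate
16 | 4,4,5,5-tetramethyl-2-[(3E,7E,11E,15E,19E,23E,28S)-4,8,12,16,20,24,28,32-octamethyltritriaconta-3,7,11,15,19,23,31-heptaen-1-yl]-1,3,2-dioxaborolane | CC1(C)OB(CC/C=C(\C)CC/C=C(\C)CC/C=C(\C)CC/C=C(\C)CC/C=C(\C)CC/C=C(\C)CCC[C@H](C)CCC=C(C)C)OC1(C)C | intermediate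
17 | 2,3,4,5-tetramethoxytoluene | Cc1cc(OC)c(OC)c(OC)c1OC | starting material
18 | 1-(chloromethyl)-2,3,4,5-tetramethoxy-6-methylbenzene | COc1c(OC)c(OC)c(CCl)c(C)c1OC | intermediate
19 | tert-butyl(dimethyl)(pent-4-yn-1-yloxy)silane | C#CCCCO[Si](C)(C)C(C)(C)C | starting material
20 | [(1E)-5-{[tert-butyl(dimethyl)silyl]oxy}-2-methylpent-1-en-1-yl](dimethyl)alane | C[Al](C)/C=C(\C)CCCO[Si](C)(C)C(C)(C)C | intermediate (not isolated)
21 | tert-butyl(dimethyl){[(4E)-4-methyl-6-(2,3,4,5-tetramethoxy-6-methylphenyl)hex-4-en-1-yl]oxy}silane | COc1c(OC)c(OC)c(C/C=C(\C)CCCO[Si](C)(C)C(C)(C)C)c(C)c1OC | intermediate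
22 | (4E)-4-methyl-6-(2,3,4,5-tetramethoxy-6-methylphenyl)hex-4-en-1-ol | COc1c(OC)c(OC)c(C/C=C(\C)CCCO)c(C)c1OC | intermediate
23 | (4E)-4-methyl-6-(2,3,4,5-tetramethoxy-6-methylphenyl)hex-4-enal | COc1c(OC)c(OC)c(C/C=C(\C)CCC=O)c(C)c1OC | intermediate
24 | 1-[(2E,6Z)-7-iodo-3-methylocta-2,6-dien-1-yl]-2,3,4,5-tetramethoxy-6-methylbenzene | COc1c(OC)c(OC)c(C/C=C(\C)CC/C=C(\I)C)c(C)c1OC | intermediate
25 | [(6E)-6-methyl-8-(2,3,4,5-tetramethoxy-6-methylphenyl)octa-2,6-dien-2-yl]lithium, lithium cis to the chain (geometry of 24 retained) | COc1c(OC)c(OC)c(C/C=C(\C)CC/C=C(\[Li])C)c(C)c1OC | intermediate (not isolated)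
26 | lithium boronate complex of 25 and 16: boron (pinacolate) bound to C7 of the aryl dienyl unit (boron cis to C5) and to C1 of the C33 alkyl chain | [Li+].COc1c(OC)c(OC)c(C/C=C(\C)CC/C=C(/C)[B-]2(CC/C=C(\C)CC/C=C(\C)CC/C=C(\C)CC/C=C(\C)CC/C=C(\C)CC/C=C(\C)CCC[C@H](C)CCC=C(C)C)OC(C)(C)C(C)(C)O2)c(C)c1OC | intermediate (not isolated)
27 | β-iodoalkyl boronic ester: skeleton of 28 with iodine on C6 and pinacolboryl on C7, anti adduct; (6S,7S,35S) drawn, the (6R,7R,35S) isomer forms alongside | COc1c(OC)c(OC)c(C/C=C(\C)CC[C@H](I)[C@](C)(B2OC(C)(C)C(C)(C)O2)CC/C=C(\C)CC/C=C(\C)CC/C=C(\C)CC/C=C(\C)CC/C=C(\C)CC/C=C(\C)CCC[C@H](C)CCC=C(C)C)c(C)c1OC | intermediate (not isolated)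
28 | 1-[(2E,6E,10E,14E,18E,22E,26E,30E,35S)-3,7,11,15,19,23,27,31,35,39-decamethyltetraconta-2,6,10,14,18,22,26,30,38-nonaen-1-yl]-2,3,4,5-tetramethoxy-6-methylbenzene | COc1c(OC)c(OC)c(C/C=C(\C)CC/C=C(\C)CC/C=C(\C)CC/C=C(\C)CC/C=C(\C)CC/C=C(\C)CC/C=C(\C)CC/C=C(\C)CCC[C@H](C)CCC=C(C)C)c(C)c1OC | intermediate
29 | 2-[(2E,6E,10E,14E,18E,22E,26E,30E,35S)-3,7,11,15,19,23,27,31,35,39-decamethyltetraconta-2,6,10,14,18,22,26,30,38-nonaen-1-yl]-5,6-dimethoxy-3-methylcyclohexa-2,5-diene-1,4-dione | COC1=C(OC)C(=O)C(C/C=C(\C)CC/C=C(\C)CC/C=C(\C)CC/C=C(\C)CC/C=C(\C)CC/C=C(\C)CC/C=C(\C)CC/C=C(\C)CCC[C@H](C)CCC=C(C)C)=C(C)C1=O | target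

**Count**

Total: 18 steps. Longest linear sequence: 13 steps (steps 1–11, 17, 18, from farnesol).

**Steps most likely to fail, with fallbacks**

1. Step 17. Iodine may be diverted into iodination or iodo‑methoxylation of the remote trisubstituted alkenes, or the 1,2‑shift may stall at the boronate stage and the complex be protonated on work‑up. The fallback forms C7–C8 with retention by a Negishi coupling; it sets out from aldehyde 23 and boronate 16 and returns at 28.
   - Aryl partner: Ohira–Bestmann homologation of 23 (dimethyl (1-diazo-2-oxopropyl)phosphonate, K2CO3, MeOH) should give the terminal alkyne 1-[(2E)-3-methylhept-2-en-6-yn-1-yl]-2,3,4,5-tetramethoxy-6-methylbenzene F1. Deprotonation (n-BuLi, THF, −78 °C) gives its lithium acetylide F2, and methylation (MeI) gives 1-[(2E)-3-methyloct-2-en-6-yn-1-yl]-2,3,4,5-tetramethoxy-6-methylbenzene F3. Hydrozirconation with excess Cp2Zr(H)Cl (THF, warmed so that the regioisomeric alkenylzirconium species equilibrate towards zirconium on the methyl‑bearing carbon) gives chlorobis(cyclopentadienyl)[(2E,6E)-6-methyl-8-(2,3,4,5-tetramethoxy-6-methylphenyl)octa-2,6-dien-2-yl]zirconium F4. Iodinolysis (I2) gives 1-[(2E,6E)-7-iodo-3-methylocta-2,6-dien-1-yl]-2,3,4,5-tetramethoxy-6-methylbenzene F5.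
   - Alkyl partner: oxidation of 16 (NaBO3·4H2O, THF/H2O) gives (3E,7E,11E,15E,19E,23E,28S)-4,8,12,16,20,24,28,32-octamethyltritriaconta-3,7,11,15,19,23,31-heptaen-1-ol F6. Iodination (I2, PPh3, imidazole) gives (3E,7E,11E,15E,19E,23E,28S)-1-iodo-4,8,12,16,20,24,28,32-octamethyltritriaconta-3,7,11,15,19,23,31-heptaene F7. Zinc insertion (Zn dust, LiCl, THF) gives [(3E,7E,11E,15E,19E,23E,28S)-4,8,12,16,20,24,28,32-octamethyltritriaconta-3,7,11,15,19,23,31-heptaen-1-yl]zinc iodide F8.
   - Union: PdCl2(dppf)-catalysed Negishi coupling of F5 with F8 (THF, rt) should give 28 with retention at C6=C7.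

2. Step 16. The basic α‑iodo ylide may enolise the aldehyde, lose iodine to give the plain ethylidene olefin, or discriminate poorly between the Z and E iodides. The fallback avoids a stereodefined iodide; it sets out from aldehyde 23 (and 16, by way of the zinc reagent F8 made as in the preceding fallback) and returns at 28.
   - Dichloro‑olefination of 23 (BrCCl3, PPh3, MeCN) gives 1-[(2E)-7,7-dichloro-3-methylhepta-2,6-dien-1-yl]-2,3,4,5-tetramethoxy-6-methylbenzene F9.
   - Trans‑selective Negishi mono‑alkylation with F8 (PdCl2(DPEphos), THF) relies on zerovalent palladium inserting into the less hindered C–Cl bond trans to the chain. It should give 1-[(2E,6Z,10E,14E,18E,22E,26E,30E,35S)-7-chloro-3,11,15,19,23,27,31,35,39-nonamethyltetraconta-2,6,10,14,18,22,26,30,38-nonaen-1-yl]-2,3,4,5-tetramethoxy-6-methylbenzene F10.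
   - Methylation of the remaining chloride with retention (Me2Zn, Pd(P(t-Bu)3)2, THF) gives 28.

3. Step 11. tert‑Butoxide may compete as a nucleophile for the allylic bromide, or substitution may occur with allylic transposition. The fallback sets out from bromide 15 and returns at 16.
   - Palladium‑catalysed borylation (B2pin2, Pd2(dba)3, THF/DMSO, 50 °C) gives the linear allylic boronate 4,4,5,5-tetramethyl-2-[(2E,6E,10E,14E,18E,22E,27S)-3,7,11,15,19,23,27,31-octamethyldotriaconta-2,6,10,14,18,22,30-heptaen-1-yl]-1,3,2-dioxaborolane F11.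
   - Matteson homologation (BrCH2Cl, n-BuLi, THF, −78 °C → rt) passes through the lithium (chloromethyl)boronate complex of F11 F12. Its allyl group migrates from boron to carbon without transposition as chloride leaves, which gives 16.

Further compounds
F1 | step 17 | 1-[(2E)-3-methylhept-2-en-6-yn-1-yl]-2,3,4,5-tetramethoxy-6-methylbenzene | COc1c(OC)c(OC)c(C/C=C(\C)CCC#C)c(C)c1OC
F2 | step 17 | lithium acetylide of F1 | COc1c(OC)c(OC)c(C/C=C(\C)CCC#C[Li])c(C)c1OC
F3 | step 17 | 1-[(2E)-3-methyloct-2-en-6-yn-1-yl]-2,3,4,5-tetramethoxy-6-methylbenzene | COc1c(OC)c(OC)c(C/C=C(\C)CCC#CC)c(C)c1OC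
F4 | step 17 | chlorobis(cyclopentadienyl)[(2E,6E)-6-methyl-8-(2,3,4,5-tetramethoxy-6-methylphenyl)octa-2,6-dien-2-yl]zirconium | COc1c(OC)c(OC)c(C/C=C(\C)CC/C=C(\C)[Zr](Cl)(C2C=CC=C2)C2C=CC=C2)c(C)c1OC
F5 | step 17 | 1-[(2E,6E)-7-iodo-3-methylocta-2,6-dien-1-yl]-2,3,4,5-tetramethoxy-6-methylbenzene | COc1c(OC)c(OC)c(C/C=C(\C)CC/C=C(\C)I)c(C)c1OC
F6 | step 17 | (3E,7E,11E,15E,19E,23E,28S)-4,8,12,16,20,24,28,32-octamethyltritriaconta-3,7,11,15,19,23,31-heptaen-1-ol | OCC/C=C(\C)CC/C=C(\C)CC/C=C(\C)CC/C=C(\C)CC/C=C(\C)CC/C=C(\C)CCC[C@H](C)CCC=C(C)C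
F7 | step 17 | (3E,7E,11E,15E,19E,23E,28S)-1-iodo-4,8,12,16,20,24,28,32-octamethyltritriaconta-3,7,11,15,19,23,31-heptaene | ICC/C=C(\C)CC/C=C(\C)CC/C=C(\C)CC/C=C(\C)CC/C=C(\C)CC/C=C(\C)CCC[C@H](C)CCC=C(C)C
F8 | step 17 | [(3E,7E,11E,15E,19E,23E,28S)-4,8,12,16,20,24,28,32-octamethyltritriaconta-3,7,11,15,19,23,31-heptaen-1-yl]zinc iodide | I[Zn]CC/C=C(\C)CC/C=C(\C)CC/C=C(\C)CC/C=C(\C)CC/C=C(\C)CC/C=C(\C)CCC[C@H](C)CCC=C(C)C
F9 | step 16 | 1-[(2E)-7,7-dichloro-3-methylhepta-2,6-dien-1-yl]-2,3,4,5-tetramethoxy-6-methylbenzene | COc1c(OC)c(OC)c(C/C=C(\C)CCC=C(Cl)Cl)c(C)c1OC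
F10 | step 16 | 1-[(2E,6Z,10E,14E,18E,22E,26E,30E,35S)-7-chloro-3,11,15,19,23,27,31,35,39-nonamethyltetraconta-2,6,10,14,18,22,26,30,38-nonaen-1-yl]-2,3,4,5-tetramethoxy-6-methylbenzene | COc1c(OC)c(OC)c(C/C=C(\C)CC/C=C(\Cl)CC/C=C(\C)CC/C=C(\C)CC/C=C(\C)CC/C=C(\C)CC/C=C(\C)CC/C=C(\C)CCC[C@H](C)CCC=C(C)C)c(C)c1OC
F11 | step 11 | 4,4,5,5-tetramethyl-2-[(2E,6E,10E,14E,18E,22E,27S)-3,7,11,15,19,23,27,31-octamethyldotriaconta-2,6,10,14,18,22,30-heptaen-1-yl]-1,3,2-dioxaborolane | CC1(C)OB(C/C=C(\C)CC/C=C(\C)CC/C=C(\C)CC/C=C(\C)CC/C=C(\C)CC/C=C(\C)CCC[C@H](C)CCC=C(C)C)OC1(C)C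
F12 | step 11 | lithium (chloromethyl)boronate complex of F11 | [Li+].ClC[B-]1(C/C=C(\C)CC/C=C(\C)CC/C=C(\C)CC/C=C(\C)CC/C=C(\C)CC/C=C(\C)CCC[C@H](C)CCC=C(C)C)OC(C)(C)C(C)(C)O1
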